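**Retrosynthetic overview**
1. Butenolide: the ring CH2OH comes from a hydroxymethyl Stille coupling on a tetronic acid triflate; the tetronic acid comes from Dieckmann closure of the acetate of an (R)-α-hydroxy ester; that ester comes from methyl (R)-glycidate (source of the only stereocentre) opened by a (Z)-alkenyl metal.
2. (6Z)-Alkene with its CH2OH: CuI-catalysed anti-carbomagnesiation of propargyl alcohol by a homoallylic Grignard reagent, then iodinolysis.
3. Cyclohexene: never closed as a six-membered ring. The chain-bearing ring carbon is inserted as a carbenoid into the C(=O)–C(CH3)2 bond of 2,2-dimethylcyclopentanone; the ring-enlarged enolate is trapped as its triflate and then methylated.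
4. Enabling feature: in the carbocycle of the target the chain-bearing sp2 carbon lies between the quaternary C(CH3)2 carbon and the methyl-bearing sp2 carbon. The ketone carbon of the cyclopentanone therefore becomes the C–CH3 carbon, its quaternary α-carbon is the migrating group, and the oxido group both drives the shift and fixes the position of the ring double bond.
5. (10E)-Alkene by Johnson–Claisen rearrangement. Ring order: cyclopentanone (purchased) → cyclohexene (step 5) → butenolide (step 12).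

Key step: step 5

Assumption: compounds 1, 2, 8, 16 and 22 and all reagents are taken as purchased; the lactone stereocentre is (R) (O > ring sp2 carbon > CH2 > H) and the CH2OH of the (6Z)-alkene is cis to the CH2 that carries the butenolide.

**Step 1**
Reactants: 1 3-[(tert-butyldimethylsilyl)oxy]propanal; 2 isopropenylmagnesium bromide
Product: 3 (±)-5-[(tert-butyldimethylsilyl)oxy]-2-methylpent-1-en-3-ol
Conditions: THF, −78 to 0 °C; then H2O
Reagents that add atoms: none
Why: Grignard 1,2-addition to an aldehyde; the carbinol stereocentre is formed racemic, which is of no consequence because step 2 converts it into the (E)-alkene.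

**Step 2**
Reactants: 3 (±)-5-[(tert-butyldimethylsilyl)oxy]-2-methylpent-1-en-3-ol
Product: 5 ethyl (4E)-7-[(tert-butyldimethylsilyl)oxy]-4-methylhept-4-enoate, via mixed ketene acetal 4 (not isolated)
Conditions: MeC(OEt)3 (6 equiv), EtCO2H (cat.), 140 °C, EtOH distilled off
Reagents that add atoms: triethyl orthoacetate, CC(OCC)(OCC)OCC
Why: Johnson–Claisen rearrangement: the mixed ketene acetal 4 rearranges through a chair transition state with the CH2CH2OTBS group equatorial, which should give the (E)-trisubstituted alkene with high selectivity and places the ester carbon three bonds from it.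

**Step 3**
Reactants: 5 ethyl (4E)-7-[(tert-butyldimethylsilyl)oxy]-4-methylhept-4-enoate
Product: 6 (4E)-7-[(tert-butyldimethylsilyl)oxy]-4-methylhept-4-enal
Conditions: i-Bu2AlH (1.05 equiv), CH2Cl2, −78 °C; then aq. potassium sodium tartrate
Reagents that add atoms: none
Why: Partial ester reduction with i-Bu2AlH: the tetrahedral aluminium hemiacetal is stable at −78 °C and releases the aldehyde only on work-up, while the silyl ether and the alkene are inert.

**Step 4**
Reactants: 6 (4E)-7-[(tert-butyldimethylsilyl)oxy]-4-methylhept-4-enal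
Product: 7 tert-butyl{[(3E)-7,7-dibromo-4-methylhept-3-en-1-yl]oxy}dimethylsilane
Conditions: P(OPh)3, Br2, CH2Cl2, −78 °C; then Et3N, 6, −78 °C to rt
Reagents that add atoms: bromine, BrBr
Why: Deoxygenative gem-dibromination of an aldehyde with the phosphite–bromine adduct (Appel-type oxyphosphonium activation of the carbonyl oxygen), which contains no free bromine and should leave the trisubstituted alkene and the silyl ether intact.

**Step 5**
Reactants: 7 tert-butyl{[(3E)-7,7-dibromo-4-methylhept-3-en-1-yl]oxy}dimethylsilane; 8 2,2-dimethylcyclopentanone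
Product: 13 2-{(3E)-6-[(tert-butyldimethylsilyl)oxy]-3-methylhex-3-en-1-yl}-3,3-dimethylcyclohex-1-en-1-yl trifluoromethanesulfonate, via lithiated dibromide 9 (not isolated), via dibromo alkoxide 10 (not isolated), via β-oxido carbenoid 11 (not isolated), via lithium enolate 12 (not isolated)
Conditions: 7, LiN(i-Pr)2 (1.1 equiv), THF–Et2O, −100 °C; 8, −100 to −78 °C; n-BuLi (1.2 equiv), −100 to −20 °C; PhNTf2 (1.3 equiv), −78 to 0 °C
Reagents that add atoms: N-phenylbis(trifluoromethanesulfonimide), O=S(=O)(N(c1ccccc1)S(=O)(=O)C(F)(F)F)C(F)(F)F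
Why: LiN(i-Pr)2 removes the CHBr2 proton of 7 and the 1,1-dibromoalkyllithium 9 adds to the carbonyl group of 8 to give alkoxide 10; bromine–lithium exchange then generates the β-oxido carbenoid 11, in which the oxido group pushes a ring carbon onto the electrophilic carbenoid carbon as bromide leaves, so that this carbon is inserted into the ring and the carbonyl oxygen reappears as the lithium enolate 12, which the triflimide traps on oxygen. The closest known reaction type is the β-oxido carbenoid one-carbon ring enlargement of cycloalkanones (dibromomethyllithium adduct, then butyllithium), including its variants with an alkyl group on the carbenoid carbon and with electrophilic trapping of the ring-enlarged enolate. No ring is closed by cyclisation: the six-membered ring arises from the five-membered ring by a 1,2-shift of a ring C–C bond (enlargement by one carbon). No stereocentre survives the step (the carbinol and carbenoid centres of 10 and 11 are destroyed), and the ring double bond is fixed because the enolate can only form between the former carbonyl carbon and the inserted carbon. The step needs migration of the quaternary C(CH3)2 carbon and not of the ring CH2 or of a chain hydrogen: the more substituted α-carbon is the better migrating group toward the electron-poor carbenoid centre, and the alkoxide-assisted shift of a carbinol substituent is expected to outrun a hydride shift from the side chain. The union joins two seven-carbon fragments at the most hindered carbon of the carbocycle, which is why 9 is generated and used below −78 °C.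

**Step 6**
Reactants: 13 2-{(3E)-6-[(tert-butyldimethylsilyl)oxy]-3-methylhex-3-en-1-yl}-3,3-dimethylcyclohex-1-en-1-yl trifluoromethanesulfonate
Product: 14 tert-butyldimethyl{[(3E)-4-methyl-6-(2,6,6-trimethylcyclohex-1-en-1-yl)hex-3-en-1-yl]oxy}silane
Conditions: MeZnCl (3 equiv), Pd(PPh3)4 (5 mol%), THF, 60 °C
Reagents that add atoms: methylzinc chloride, C[Zn]Cl
Why: Negishi coupling of an enol triflate: zerovalent palladium inserts into the C–OTf bond, methyl is transferred from zinc and reductive elimination gives the tetrasubstituted ring alkene without migration of the double bond.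

**Step 7**
Reactants: 14 tert-butyldimethyl{[(3E)-4-methyl-6-(2,6,6-trimethylcyclohex-1-en-1-yl)hex-3-en-1-yl]oxy}silane
Product: 15 2-[(3E)-6-bromo-3-methylhex-3-en-1-yl]-1,3,3-trimethylcyclohex-1-ene
Conditions: PPh3, Br2 (gives Ph3PBr2), CH2Cl2, 0 °C to rt
Reagents that add atoms: bromine, BrBr
Why: Direct conversion of a primary silyl ether into the bromide with Ph3PBr2 (oxyphosphonium formation with loss of the silyl bromide, then SN2 by bromide) under neutral conditions that should not protonate the acid-sensitive 1,5-diene.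

**Step 8**
Reactants: 15 2-[(3E)-6-bromo-3-methylhex-3-en-1-yl]-1,3,3-trimethylcyclohex-1-ene; 16 prop-2-yn-1-ol
Product: 20 (2Z)-3-iodo-2-[(3E)-4-methyl-6-(2,6,6-trimethylcyclohex-1-en-1-yl)hex-3-en-1-yl]prop-2-en-1-ol, via Grignard reagent 17 (not isolated), via chloromagnesium propargyl alkoxide 18 (not isolated), via alkenylmagnesium chelate 19 (not isolated)
Conditions: 15, Mg, THF, 40 °C; separately 16, i-PrMgCl (1.0 equiv), THF, −20 °C; combine, CuI (10 mol%), −10 °C to rt; I2, −20 °C; then H2O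
Reagents that add atoms: iodine, II
Why: Copper-catalysed anti-carbomagnesiation of a propargylic alkoxide: the alkyl group is delivered to the internal alkyne carbon and magnesium to the terminal carbon on the side of the CH2O group (five-membered chelate 19), and iodinolysis with retention fixes the (Z)-geometry of the trisubstituted alkene.

**Step 9**
Reactants: 20 (2Z)-3-iodo-2-[(3E)-4-methyl-6-(2,6,6-trimethylcyclohex-1-en-1-yl)hex-3-en-1-yl]prop-2-en-1-ol
Product: 21 tert-butyl{[(2Z)-3-iodo-2-[(3E)-4-methyl-6-(2,6,6-trimethylcyclohex-1-en-1-yl)hex-3-en-1-yl]prop-2-en-1-yl]oxy}dimethylsilane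
Conditions: TBSCl, imidazole, CH2Cl2, 0 °C to rt
Reagents that add atoms: tert-butyldimethylsilyl chloride, CC(C)(C)[Si](C)(C)Cl
Why: Standard silylation of a primary allylic alcohol, which removes the acidic proton before the halogen–metal exchange.

**Step 10**
Reactants: 21 tert-butyl{[(2Z)-3-iodo-2-[(3E)-4-methyl-6-(2,6,6-trimethylcyclohex-1-en-1-yl)hex-3-en-1-yl]prop-2-en-1-yl]oxy}dimethylsilane; 22 methyl (2R)-oxirane-2-carboxylate
Product: 25 methyl (2R,4Z,8E)-5-{[(tert-butyldimethylsilyl)oxy]methyl}-2-hydroxy-9-methyl-11-(2,6,6-trimethylcyclohex-1-en-1-yl)undeca-4,8-dienoate, via alkenyllithium 23 (not isolated), via alkenylmagnesium bromide 24 (not isolated)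
Conditions: t-BuLi (2.1 equiv), Et2O, −78 °C; MgBr2·OEt2, −78 °C; CuI (10 mol%), 22, THF, −40 to −20 °C; then H2O
Reagents that add atoms: none
Why: Iodine–lithium exchange with retention of alkene geometry, transmetalation to magnesium and CuI-catalysed SN2 opening of the glycidic ester at its CH2 carbon; the stereocentre of 22 is not touched, so the (R)-α-hydroxy ester results, and the mixture is held at −78 °C in Et2O until transmetalation so that silyl migration from oxygen to the alkenyl carbon cannot intervene.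

**Step 11**
Reactants: 25 methyl (2R,4Z,8E)-5-{[(tert-butyldimethylsilyl)oxy]methyl}-2-hydroxy-9-methyl-11-(2,6,6-trimethylcyclohex-1-en-1-yl)undeca-4,8-dienoate
Product: 26 methyl (2R,4Z,8E)-2-acetoxy-5-{[(tert-butyldimethylsilyl)oxy]methyl}-9-methyl-11-(2,6,6-trimethylcyclohex-1-en-1-yl)undeca-4,8-dienoate
Conditions: Ac2O, pyridine, DMAP (cat.), CH2Cl2, 0 °C
Reagents that add atoms: acetic anhydride, CC(=O)OC(C)=O
Why: DMAP-catalysed acetylation of the secondary alcohol, which installs the two carbons that become the lactone carbonyl and its α-carbon.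

**Step 12**
Reactants: 26 methyl (2R,4Z,8E)-2-acetoxy-5-{[(tert-butyldimethylsilyl)oxy]methyl}-9-methyl-11-(2,6,6-trimethylcyclohex-1-en-1-yl)undeca-4,8-dienoate
Product: 27 (5R)-5-[(2Z,6E)-3-{[(tert-butyldimethylsilyl)oxy]methyl}-7-methyl-9-(2,6,6-trimethylcyclohex-1-en-1-yl)nona-2,6-dien-1-yl]-4-hydroxyfuran-2(5H)-one
Conditions: LiN(SiMe3)2 (2.5 equiv), THF, −78 to 0 °C; then cold 1 M HCl
Reagents that add atoms: none
Why: Dieckmann-type condensation (5-exo-trig): the kinetically formed acetate enolate attacks the neighbouring methyl ester and the product is held as its tetronate anion until acidification, which should protect the stereocentre from epimerisation.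

**Step 13**
Reactants: 27 (5R)-5-[(2Z,6E)-3-{[(tert-butyldimethylsilyl)oxy]methyl}-7-methyl-9-(2,6,6-trimethylcyclohex-1-en-1-yl)nona-2,6-dien-1-yl]-4-hydroxyfuran-2(5H)-one
Product: 28 (2R)-2-[(2Z,6E)-3-{[(tert-butyldimethylsilyl)oxy]methyl}-7-methyl-9-(2,6,6-trimethylcyclohex-1-en-1-yl)nona-2,6-dien-1-yl]-5-oxo-2,5-dihydrofuran-3-yl trifluoromethanesulfonate
Conditions: Tf2O, i-Pr2NEt, CH2Cl2, −78 °C
Reagents that add atoms: trifluoromethanesulfonic anhydride, O=S(=O)(OS(=O)(=O)C(F)(F)F)C(F)(F)F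
Why: O-Sulfonylation of the vinylogous acid at −78 °C gives the enol triflate, a β-triflyloxy enoate that is activated for oxidative addition.

**Step 14**
Reactants: 28 (2R)-2-[(2Z,6E)-3-{[(tert-butyldimethylsilyl)oxy]methyl}-7-methyl-9-(2,6,6-trimethylcyclohex-1-en-1-yl)nona-2,6-dien-1-yl]-5-oxo-2,5-dihydrofuran-3-yl trifluoromethanesulfonate
Product: 29 (5R)-5-[(2Z,6E)-3-{[(tert-butyldimethylsilyl)oxy]methyl}-7-methyl-9-(2,6,6-trimethylcyclohex-1-en-1-yl)nona-2,6-dien-1-yl]-4-(hydroxymethyl)furan-2(5H)-one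
Conditions: Bu3SnCH2OH (1.5 equiv), Pd(PPh3)4 (5 mol%), LiCl (3 equiv), 1,4-dioxane, 90 °C
Reagents that add atoms: (tributylstannyl)methanol, CCCC[Sn](CCCC)(CCCC)CO
Why: Stille coupling of the enol triflate with (tributylstannyl)methanol under zerovalent palladium catalysis with LiCl transfers the hydroxymethyl group to the β-carbon of the butenolide under neutral conditions that should not epimerise the γ-stereocentre.

**Step 15**
Reactants: 29 (5R)-5-[(2Z,6E)-3-{[(tert-butyldimethylsilyl)oxy]methyl}-7-methyl-9-(2,6,6-trimethylcyclohex-1-en-1-yl)nona-2,6-dien-1-yl]-4-(hydroxymethyl)furan-2(5H)-one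
Product: 30 (6Z)-neomanoalide, (5R)-4-(hydroxymethyl)-5-[(2Z,6E)-3-(hydroxymethyl)-7-methyl-9-(2,6,6-trimethylcyclohex-1-en-1-yl)nona-2,6-dien-1-yl]furan-2(5H)-one
Conditions: HF·pyridine, pyridine, THF, 0 °C to rt
Reagents that add atoms: none
Why: Fluoride-mediated cleavage of the primary silyl ether under buffered, weakly acidic conditions that the butenolide and the three alkenes should tolerate.

**Compound list**
1 | 3-[(tert-butyldimethylsilyl)oxy]propanal | O=CCCO[Si](C)(C)C(C)(C)C | starting material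
2 | isopropenylmagnesium bromide | C=C(C)[Mg]Br | starting material
3 | (±)-5-[(tert-butyldimethylsilyl)oxy]-2-methylpent-1-en-3-ol | C=C(C)C(O)CCO[Si](C)(C)C(C)(C)C | intermediate
4 | tert-butyl{[3-(1-ethoxyethenyloxy)-4-methylpent-4-en-1-yl]oxy}dimethylsilane (mixed ketene acetal, racemic) | C=C(OCC)OC(CCO[Si](C)(C)C(C)(C)C)C(C)=C | intermediate
5 | ethyl (4E)-7-[(tert-butyldimethylsilyl)oxy]-4-methylhept-4-enoate | CCOC(=O)CC/C(C)=C/CCO[Si](C)(C)C(C)(C)C | intermediate
6 | (4E)-7-[(tert-butyldimethylsilyl)oxy]-4-methylhept-4-enal | O=CCC/C(C)=C/CCO[Si](C)(C)C(C)(C)C | intermediate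
7 | tert-butyl{[(3E)-7,7-dibromo-4-methylhept-3-en-1-yl]oxy}dimethylsilane | BrC(Br)CC/C(C)=C/CCO[Si](C)(C)C(C)(C)C | intermediate
8 | 2,2-dimethylcyclopentanone | CC1(C)CCCC1=O | starting material
9 | {(4E)-1,1-dibromo-7-[(tert-butyldimethylsilyl)oxy]-4-methylhept-4-en-1-yl}lithium | [Li]C(Br)(Br)CC/C(C)=C/CCO[Si](C)(C)C(C)(C)C | intermediate
10 | lithium 1-{(4E)-1,1-dibromo-7-[(tert-butyldimethylsilyl)oxy]-4-methylhept-4-en-1-yl}-2,2-dimethylcyclopentan-1-olate (racemic) | [Li]OC1(C(Br)(Br)CC/C(C)=C/CCO[Si](C)(C)C(C)(C)C)CCCC1(C)C | intermediate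
11 | lithium 1-{(4E)-1-bromo-1-lithio-7-[(tert-butyldimethylsilyl)oxy]-4-methylhept-4-en-1-yl}-2,2-dimethylcyclopentan-1-olate (β-oxido carbenoid, mixture of isomers) | [Li]OC1(C([Li])(Br)CC/C(C)=C/CCO[Si](C)(C)C(C)(C)C)CCCC1(C)C | intermediate
12 | lithium 2-{(3E)-6-[(tert-butyldimethylsilyl)oxy]-3-methylhex-3-en-1-yl}-3,3-dimethylcyclohex-1-en-1-olate | [Li]OC1=C(CC/C(C)=C/CCO[Si](C)(C)C(C)(C)C)C(C)(C)CCC1 | intermediate
13 | 2-{(3E)-6-[(tert-butyldimethylsilyl)oxy]-3-methylhex-3-en-1-yl}-3,3-dimethylcyclohex-1-en-1-yl trifluoromethanesulfonate | FC(F)(F)S(=O)(=O)OC1=C(CC/C(C)=C/CCO[Si](C)(C)C(C)(C)C)C(C)(C)CCC1 | intermediate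
14 | tert-butyldimethyl{[(3E)-4-methyl-6-(2,6,6-trimethylcyclohex-1-en-1-yl)hex-3-en-1-yl]oxy}silane | CC1=C(CC/C(C)=C/CCO[Si](C)(C)C(C)(C)C)C(C)(C)CCC1 | intermediate
15 | 2-[(3E)-6-bromo-3-methylhex-3-en-1-yl]-1,3,3-trimethylcyclohex-1-ene | CC1=C(CC/C(C)=C/CCBr)C(C)(C)CCC1 | intermediate
16 | prop-2-yn-1-ol | C#CCO | starting material
17 | [(3E)-4-methyl-6-(2,6,6-trimethylcyclohex-1-en-1-yl)hex-3-en-1-yl]magnesium bromide | CC1=C(CC/C(C)=C/CC[Mg]Br)C(C)(C)CCC1 | intermediate
18 | chloromagnesium prop-2-yn-1-olate | C#CCO[Mg]Cl | intermediate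
19 | (Z)-alkenylmagnesium bromide with cis CH2OMgCl group (chelate from carbomagnesiation) | CC1=C(CC/C(C)=C/CC/C(CO[Mg]Cl)=C/[Mg]Br)C(C)(C)CCC1 | intermediate
20 | (2Z)-3-iodo-2-[(3E)-4-methyl-6-(2,6,6-trimethylcyclohex-1-en-1-yl)hex-3-en-1-yl]prop-2-en-1-ol | CC1=C(CC/C(C)=C/CC/C(CO)=C/I)C(C)(C)CCC1 | intermediate
21 | tert-butyl{[(2Z)-3-iodo-2-[(3E)-4-methyl-6-(2,6,6-trimethylcyclohex-1-en-1-yl)hex-3-en-1-yl]prop-2-en-1-yl]oxy}dimethylsilane | CC1=C(CC/C(C)=C/CC/C(CO[Si](C)(C)C(C)(C)C)=C/I)C(C)(C)CCC1 | intermediate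
22 | methyl (2R)-oxirane-2-carboxylate (methyl (R)-glycidate) | COC(=O)[C@H]1CO1 | starting material
23 | (Z)-alkenyllithium from 21 | CC1=C(CC/C(C)=C/CC/C(CO[Si](C)(C)C(C)(C)C)=C/[Li])C(C)(C)CCC1 | intermediate
24 | (Z)-alkenylmagnesium bromide from 23 | CC1=C(CC/C(C)=C/CC/C(CO[Si](C)(C)C(C)(C)C)=C/[Mg]Br)C(C)(C)CCC1 | intermediate
25 | methyl (2R,4Z,8E)-5-{[(tert-butyldimethylsilyl)oxy]methyl}-2-hydroxy-9-methyl-11-(2,6,6-trimethylcyclohex-1-en-1-yl)undeca-4,8-dienoate | CC1=C(CC/C(C)=C/CC/C(CO[Si](C)(C)C(C)(C)C)=C/C[C@@H](O)C(=O)OC)C(C)(C)CCC1 | intermediate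
26 | methyl (2R,4Z,8E)-2-acetoxy-5-{[(tert-butyldimethylsilyl)oxy]methyl}-9-methyl-11-(2,6,6-trimethylcyclohex-1-en-1-yl)undeca-4,8-dienoate | CC1=C(CC/C(C)=C/CC/C(CO[Si](C)(C)C(C)(C)C)=C/C[C@@H](OC(C)=O)C(=O)OC)C(C)(C)CCC1 | intermediate
27 | (5R)-5-[(2Z,6E)-3-{[(tert-butyldimethylsilyl)oxy]methyl}-7-methyl-9-(2,6,6-trimethylcyclohex-1-en-1-yl)nona-2,6-dien-1-yl]-4-hydroxyfuran-2(5H)-one | CC1=C(CC/C(C)=C/CC/C(CO[Si](C)(C)C(C)(C)C)=C/C[C@H]2OC(=O)C=C2O)C(C)(C)CCC1 | intermediate
28 | (2R)-2-[(2Z,6E)-3-{[(tert-butyldimethylsilyl)oxy]methyl}-7-methyl-9-(2,6,6-trimethylcyclohex-1-en-1-yl)nona-2,6-dien-1-yl]-5-oxo-2,5-dihydrofuran-3-yl trifluoromethanesulfonate | CC1=C(CC/C(C)=C/CC/C(CO[Si](C)(C)C(C)(C)C)=C/C[C@H]2OC(=O)C=C2OS(=O)(=O)C(F)(F)F)C(C)(C)CCC1 | intermediate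
29 | (5R)-5-[(2Z,6E)-3-{[(tert-butyldimethylsilyl)oxy]methyl}-7-methyl-9-(2,6,6-trimethylcyclohex-1-en-1-yl)nona-2,6-dien-1-yl]-4-(hydroxymethyl)furan-2(5H)-one | CC1=C(CC/C(C)=C/CC/C(CO[Si](C)(C)C(C)(C)C)=C/C[C@H]2OC(=O)C=C2CO)C(C)(C)CCC1 | intermediate
30 | (6Z)-neomanoalide, (5R)-4-(hydroxymethyl)-5-[(2Z,6E)-3-(hydroxymethyl)-7-methyl-9-(2,6,6-trimethylcyclohex-1-en-1-yl)nona-2,6-dien-1-yl]furan-2(5H)-one | CC1=C(CC/C(C)=C/CC/C(=C/C[C@H]2OC(=O)C=C2CO)CO)C(C)(C)CCC1 | target

**Summary**
Total step count: 15. Longest linear sequence: 15 steps (1 to 30); compounds 2, 8, 16 and 22 enter as purchased building blocks.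

**Steps most likely to fail**

Step 5. The bulky lithiated dibromide 9 may act as a base toward ketone 8 (enolisation, or reversal of the addition) instead of forming the congested alkoxide 10. The 1,2-shift may also be diverted to migration of the ring CH2 or to a hydride shift from the chain. The fallback makes the carbocycle by a different ring enlargement and attaches the chain afterwards. Purchased 1,2-dimethylcyclopentene is cyclopropanated with CHBr3 and KOt-Bu to 6,6-dibromo-1,5-dimethylbicyclo[3.1.0]hexane F1. Me3Al in CH2Cl2 acts as halophile and triggers the disrotatory opening of the cyclopropane, so that the five-membered ring becomes six-membered; the allylic bromide 2,3-dibromo-1,3-dimethylcyclohex-1-ene F2 and its symmetrical 2-bromoallyl cation are methylated at either terminus to the same 2-bromo-1,3,3-trimethylcyclohex-1-ene F3. The chain sets out from ester 5. LiOH gives (4E)-7-[(tert-butyldimethylsilyl)oxy]-4-methylhept-4-enoic acid F4, which is converted with N-hydroxypyridine-2-thione and dicyclohexylcarbodiimide into the thiohydroxamate ester F5. Photolysis of F5 with CHI3 (radical iododecarboxylation) should give tert-butyl{[(3E)-6-iodo-4-methylhex-3-en-1-yl]oxy}dimethylsilane F6, and zinc insertion gives the alkylzinc iodide F7. Negishi coupling of F7 with F3 under Pd(P(t-Bu)3)2 catalysis comes back to the route at compound 14.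

Step 8. Deprotonation of the alkyne C–H by Grignard reagent 17 and slow carbometalation may consume the advanced Grignard reagent. The fallback makes the (Z)-alkene by a Wittig reaction of an α-silyloxy ketone with a non-stabilised ylide, a combination that places the CH2O group cis to the ylide-derived substituent. It sets out from Grignard reagent 17, which is acylated with purchased 2-[(tert-butyldimethylsilyl)oxy]-N-methoxy-N-methylacetamide to (5E)-1-[(tert-butyldimethylsilyl)oxy]-6-methyl-8-(2,6,6-trimethylcyclohex-1-en-1-yl)oct-5-en-2-one F8. Purchased (R)-4-(2-hydroxyethyl)-2,2-dimethyl-1,3-dioxolane is converted with I2, PPh3 and imidazole into (4R)-4-(2-iodoethyl)-2,2-dimethyl-1,3-dioxolane F9, then with PPh3 into the phosphonium iodide F10, and with NaN(SiMe3)2 into the ylide F11. Reaction of F11 with F8 at −78 °C should give the (Z)-alkene acetonide F12. CuCl2·2H2O in MeCN removes the acetonide to give the (R)-1,2-diol F13. TEMPO with NaOCl and NaClO2 oxidises the primary alcohol to the α-hydroxy acid F14, and Me3SiCHN2 in MeOH esterifies it, which comes back to the route at compound 25.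

Step 14. Transfer of the hydroxymethyl group from tin may be slow, while triflate 28 decomposes or epimerises at the lactone stereocentre at the temperature needed. The fallback avoids the tetronic acid altogether and closes the butenolide by an intramolecular Wittig reaction. It sets out from compound 25, which MeNH(OMe)·HCl and i-PrMgCl convert into the N-methoxy-N-methylamide F15. (Tributylstannyl)methanol and ethyl vinyl ether (pyridinium p-toluenesulfonate) give tributyl[(1-ethoxyethoxy)methyl]stannane F16, and n-BuLi converts it into [(1-ethoxyethoxy)methyl]lithium F17. Addition of F17 (3 equiv) to F15 gives the α-hydroxy ketone F18. (Triphenylphosphoranylidene)ketene in toluene at 80 °C acylates the secondary hydroxyl group and the resulting ester ylide closes onto the ketone to give the butenolide acetal F19. Aqueous HF in MeCN removes the silyl ether and the acetal together, which comes back to the route at compound 30.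

**Further compounds**
F1 | step 5 | 6,6-dibromo-1,5-dimethylbicyclo[3.1.0]hexane (cis-fused) | CC12CCCC1(C)C2(Br)Br
F2 | step 5 | 2,3-dibromo-1,3-dimethylcyclohex-1-ene (racemic, not isolated) | CC1=C(Br)C(C)(Br)CCC1
F3 | step 5 | 2-bromo-1,3,3-trimethylcyclohex-1-ene | CC1=C(Br)C(C)(C)CCC1
F4 | step 5 | (4E)-7-[(tert-butyldimethylsilyl)oxy]-4-methylhept-4-enoic acid | OC(=O)CC/C(C)=C/CCO[Si](C)(C)C(C)(C)C
F5 | step 5 | 2-thioxopyridin-1(2H)-yl (4E)-7-[(tert-butyldimethylsilyl)oxy]-4-methylhept-4-enoate | S=C1C=CC=CN1OC(=O)CC/C(C)=C/CCO[Si](C)(C)C(C)(C)C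
F6 | step 5 | tert-butyl{[(3E)-6-iodo-4-methylhex-3-en-1-yl]oxy}dimethylsilane | ICC/C(C)=C/CCO[Si](C)(C)C(C)(C)C
F7 | step 5 | {(3E)-6-[(tert-butyldimethylsilyl)oxy]-3-methylhex-3-en-1-yl}zinc iodide | I[Zn]CC/C(C)=C/CCO[Si](C)(C)C(C)(C)C
F8 | step 8 | (5E)-1-[(tert-butyldimethylsilyl)oxy]-6-methyl-8-(2,6,6-trimethylcyclohex-1-en-1-yl)oct-5-en-2-one | CC1=C(CC/C(C)=C/CCC(=O)CO[Si](C)(C)C(C)(C)C)C(C)(C)CCC1
F9 | step 8 | (4R)-4-(2-iodoethyl)-2,2-dimethyl-1,3-dioxolane | ICC[C@H]1OC(C)(C)OC1
F10 | step 8 | {2-[(4R)-2,2-dimethyl-1,3-dioxolan-4-yl]ethyl}triphenylphosphonium iodide | [I-].C(C[C@H]1OC(C)(C)OC1)[P+](c1ccccc1)(c1ccccc1)c1ccccc1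
F11 | step 8 | {2-[(4R)-2,2-dimethyl-1,3-dioxolan-4-yl]ethylidene}triphenylphosphorane | C(C[C@H]1OC(C)(C)OC1)=P(c1ccccc1)(c1ccccc1)c1ccccc1
F12 | step 8 | tert-butyl{[(2Z,6E)-2-{2-[(4R)-2,2-dimethyl-1,3-dioxolan-4-yl]ethylidene}-6-methyl-8-(2,6,6-trimethylcyclohex-1-en-1-yl)oct-6-en-1-yl]oxy}dimethylsilane | CC1=C(CC/C(C)=C/CC/C(CO[Si](C)(C)C(C)(C)C)=C/C[C@H]2OC(C)(C)OC2)C(C)(C)CCC1
F13 | step 8 | (2R,4Z,8E)-5-{[(tert-butyldimethylsilyl)oxy]methyl}-9-methyl-11-(2,6,6-trimethylcyclohex-1-en-1-yl)undeca-4,8-diene-1,2-diol | CC1=C(CC/C(C)=C/CC/C(CO[Si](C)(C)C(C)(C)C)=C/C[C@@H](O)CO)C(C)(C)CCC1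
F14 | step 8 | (2R,4Z,8E)-5-{[(tert-butyldimethylsilyl)oxy]methyl}-2-hydroxy-9-methyl-11-(2,6,6-trimethylcyclohex-1-en-1-yl)undeca-4,8-dienoic acid | CC1=C(CC/C(C)=C/CC/C(CO[Si](C)(C)C(C)(C)C)=C/C[C@@H](O)C(O)=O)C(C)(C)CCC1
F15 | step 14 | (2R,4Z,8E)-5-{[(tert-butyldimethylsilyl)oxy]methyl}-2-hydroxy-N-methoxy-N,9-dimethyl-11-(2,6,6-trimethylcyclohex-1-en-1-yl)undeca-4,8-dienamide | CC1=C(CC/C(C)=C/CC/C(CO[Si](C)(C)C(C)(C)C)=C/C[C@@H](O)C(=O)N(C)OC)C(C)(C)CCC1
F16 | step 14 | tributyl[(1-ethoxyethoxy)methyl]stannane (racemic) | CCCC[Sn](CCCC)(CCCC)COC(C)OCC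
F17 | step 14 | [(1-ethoxyethoxy)methyl]lithium | [Li]COC(C)OCC
F18 | step 14 | (3R,5Z,9E)-6-{[(tert-butyldimethylsilyl)oxy]methyl}-1-(1-ethoxyethoxy)-3-hydroxy-10-methyl-12-(2,6,6-trimethylcyclohex-1-en-1-yl)dodeca-5,9-dien-2-one (acetal epimers) | CC1=C(CC/C(C)=C/CC/C(CO[Si](C)(C)C(C)(C)C)=C/C[C@@H](O)C(=O)COC(C)OCC)C(C)(C)CCC1
F19 | step 14 | (5R)-5-[(2Z,6E)-3-{[(tert-butyldimethylsilyl)oxy]methyl}-7-methyl-9-(2,6,6-trimethylcyclohex-1-en-1-yl)nona-2,6-dien-1-yl]-4-[(1-ethoxyethoxy)methyl]furan-2(5H)-one (acetal epimers) | CC1=C(CC/C(C)=C/CC/C(CO[Si](C)(C)C(C)(C)C)=C/C[C@H]2OC(=O)C=C2COC(C)OCC)C(C)(C)CCC1
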